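A direct plan would start from the formylated, mono-O-methylated arene 2,6-dihydroxy-4-methoxy-3-methylbenzaldehyde A1 and protect both phenols as benzyl ethers.
It would extend the aldehyde by a Horner–Wadsworth–Emmons reaction to the (E)-pentenone A2, reduce this to a silyl enol ether and build ring A on the side chain with malonyl dichloride A3.
This would give the bis-benzylated diarylmethane triol A4; hydrogenolysis and a twofold Friedel–Crafts butanoylation of both rings would finish.
Weak point 1, the mono-O-methylation that leads to A1: one equivalent of reagent would have to pick one of three phenols, so over- and mis-methylated material would burden the first stage.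
Weak point 2, the ring A construction from the enol ether and A3: O-acylation to pyranones and double capture would compete, and C,C-closure to a phloroglucinol would be untested on such a substrate.
Weak point 3, the final double acylation in a strong Lewis acid on the electron-rich bis(hydroxyaryl)methane: acid cleavage and scrambling of the methylene bridge, or xanthene formation, would threaten the sequence at its end, and the benzyl on/off pair would build nothing.

**Retrosynthetic overview**
The methylene bridge would be formed last: the ortho-quinone methide from a ring B Mannich base is captured by the one free carbon of the ring A ketone, itself one acylation away from a commercial arene.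
Ring B would not come from an arene: its bonds C1–C2 and C3–C4 would be made in one operation by insertion of the two-carbon enolate of a β-amino ester into 4-methoxy-3-methyl-6-propyl-2-pyranone (lactone opening, Dieckmann closure, aromatisation).
In this ring transformation the pyranone C4–OMe becomes the aryl methyl ether between methyl and butanoyl, C3–CH3 the aryl methyl, and C6 with its propyl group and the ring oxygen the butanoyl group; the amino ester brings the benzylic carbon as a latent quinone methide.
The single acidic hydroxyl of the hydroxypyranone is methylated before any phenol exists, both butanoyl groups are in place before the rings are joined, and no protecting group is needed.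
Ring order: ring A is bought as an arene and acylated, ring B is closed in the key step, the bridge comes last.

Key step: step 3

Assumption: the target has no stereocentre and no stereogenic double bond, so no stereocontrol is required; it is drawn as the hydroxyaryl ketone tautomer.

Step 1
Reactants: 1 ethyl 2-methyl-3-oxobutanoate; 2 methyl butanoate
Product: 4 4-hydroxy-3-methyl-6-propyl-2H-pyran-2-one, via ethyl 2-methyl-3,5-dioxooctanoate 3 (not isolated)
Conditions: 1 (2.2 equiv), NaH then n-BuLi (2.2 equiv each), THF, 0 °C; 2 (1.0 equiv), 0 °C to rt; aq. HCl; then DBU (0.2 equiv), toluene, reflux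
Reagents that add atoms: methyl butanoate (compound 2), CCCC(=O)OC
Why: Huckin–Weiler acylation of the β-keto ester dianion at its γ-carbon by the ester (crossed Claisen condensation) should give 3, whose C5 enol oxygen then displaces ethoxide under base catalysis (lactonisation) to give the 4-hydroxy-2-pyranone with methyl at C3 and propyl at C6.

Step 2
Reactants: 4 4-hydroxy-3-methyl-6-propyl-2H-pyran-2-one
Product: 5 4-methoxy-3-methyl-6-propyl-2H-pyran-2-one
Conditions: Me2SO4 (1.2 equiv), K2CO3 (1.5 equiv), acetone, reflux
Reagents that add atoms: dimethyl sulfate, COS(=O)(=O)OC
Why: Williamson-type O-methylation of the vinylogous acid, which with dimethyl sulfate and carbonate in acetone should give mainly the 4-methoxy-2-pyranone and not the 2-methoxy-4-pyranone; this one methylation fixes the future aryl methyl ether.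

Step 3
Reactants: 5 4-methoxy-3-methyl-6-propyl-2H-pyran-2-one; 6 methyl 3-(dimethylamino)propanoate
Product: 8 1-{3-[(dimethylamino)methyl]-2,4-dihydroxy-6-methoxy-5-methylphenyl}butan-1-one, via ring-opened 3,7-dioxodec-4-enoate 7 (not isolated)
Conditions: 6 (2.2 equiv), LiN(iPr)2 (2.2 equiv), THF, −78 °C; 5, −78 to 0 °C; then MeOH, rt; aq. NH4Cl, extraction at pH 8
Reagents that add atoms: methyl 3-(dimethylamino)propanoate (compound 6), CN(C)CCC(=O)OC
Why: Proposed new method: the lithium enolate of 6 should add to the lactone carbonyl C2 of 5 and the lactol alkoxide should collapse by expelling the ring oxygen as the dienolate of the propyl ketone (an irreversible enol-lactone acyl transfer that forms C3–C4 of the future ring, numbering of 8, and gives 7), after which the carbon between the methoxy-bearing carbon and the propyl ketone attacks the methyl ester in a Dieckmann closure (C1–C2), methoxide leaves and the trione enolises to the arene. The closest known reaction types are the Fujimoto–Belleau opening of enol lactones by carbanions, the Staunton–Weinreb condensation of carbanions with methoxypyranones and the Harris Claisen cyclisation of 3,5,7-triketo esters to acylphloroglucinols. Ring B closes by a 6-(enolexo)-exo-trig attack, made possible by the (E)-double bond of 7, which is inherited from the pyranone ring and holds the nucleophilic carbon and the ester-bearing acyl group cis. No stereocentre survives, since the one sp3 centre of 7 is erased on aromatisation. The step needs attack at C2 instead of conjugate attack at C6 or deprotonation of the propyl group, which the hard lithium enolate at −78 °C, the substituted C6 and the reversibility of proton transfer against the irreversible ring opening should secure; it also needs Claisen and not aldol closure, which the strongly basic medium favours and the dimethylaminomethyl branch enforces, because an aldol product with a quaternary carbon could not aromatise. The positions of all six substituents, including the methoxy group between methyl and butanoyl, follow from the connectivity of 5.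

Step 4
Reactants: 9 2-methylphloroglucinol (2-methylbenzene-1,3,5-triol); 10 butanoyl chloride
Product: 11 1-(2,4,6-trihydroxy-3-methylphenyl)butan-1-one
Conditions: 10 (1.1 equiv), AlCl3 (3.5 equiv), nitrobenzene/CH2Cl2, 0 °C to rt; aq. HCl
Reagents that add atoms: butanoyl chloride (compound 10), CCCC(=O)Cl
Why: Friedel–Crafts C-acylation; the two free ring carbons of 9 are equivalent and the first acyl group deactivates the ring as a hydrogen-bonded ortho-hydroxyaryl ketone, so monoacylation should dominate.

Step 5
Reactants: 8 1-{3-[(dimethylamino)methyl]-2,4-dihydroxy-6-methoxy-5-methylphenyl}butan-1-one; 11 1-(2,4,6-trihydroxy-3-methylphenyl)butan-1-one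
Product: 12 1-{3-[(3-butanoyl-2,6-dihydroxy-4-methoxy-5-methylphenyl)methyl]-2,4,6-trihydroxy-5-methylphenyl}butan-1-one
Conditions: 11 (1.3 equiv), 1,4-dioxane, 100 °C, argon sweep
Reagents that add atoms: 1-(2,4,6-trihydroxy-3-methylphenyl)butan-1-one (compound 11), CCCC(=O)c1c(O)cc(O)c(C)c1O
Why: Thermal loss of dimethylamine from the phenolic Mannich base gives an ortho-quinone methide, which the single free, doubly hydroxyl-flanked carbon of 11 should attack in a conjugate Friedel–Crafts alkylation; 8 has no free ring carbon, so only the cross-product can form, and no acid is present to scramble the bridge.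

**Compound list**
1 | ethyl 2-methyl-3-oxobutanoate (ethyl 2-methylacetoacetate) | CCOC(=O)C(C)C(C)=O | starting material
2 | methyl butanoate | CCCC(=O)OC | starting material
3 | ethyl 2-methyl-3,5-dioxooctanoate (racemic, not isolated) | CCCC(=O)CC(=O)C(C)C(=O)OCC | intermediate
4 | 4-hydroxy-3-methyl-6-propyl-2H-pyran-2-one | CCCC1=CC(O)=C(C)C(=O)O1 | intermediate
5 | 4-methoxy-3-methyl-6-propyl-2H-pyran-2-one | CCCC1=CC(OC)=C(C)C(=O)O1 | intermediate
6 | methyl 3-(dimethylamino)propanoate | CN(C)CCC(=O)OC | starting material
7 | methyl (4E)-2-[(dimethylamino)methyl]-5-methoxy-4-methyl-3,7-dioxodec-4-enoate (racemic, present as its enolates, not isolated) | COC(=O)C(CN(C)C)C(=O)/C(C)=C(/OC)CC(=O)CCC | intermediate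
8 | 1-{3-[(dimethylamino)methyl]-2,4-dihydroxy-6-methoxy-5-methylphenyl}butan-1-one | CCCC(=O)c1c(O)c(CN(C)C)c(O)c(C)c1OC | intermediate
9 | 2-methylphloroglucinol (2-methylbenzene-1,3,5-triol) | Cc1c(O)cc(O)cc1O | starting material
10 | butanoyl chloride | CCCC(=O)Cl | starting material
11 | 1-(2,4,6-trihydroxy-3-methylphenyl)butan-1-one | CCCC(=O)c1c(O)cc(O)c(C)c1O | intermediate
12 | 1-{3-[(3-butanoyl-2,6-dihydroxy-4-methoxy-5-methylphenyl)methyl]-2,4,6-trihydroxy-5-methylphenyl}butan-1-one | CCCC(=O)c1c(O)c(C)c(O)c(Cc2c(O)c(C)c(OC)c(C(=O)CCC)c2O)c1O | target

Total step count: 5. Longest linear sequence: 4 steps (steps 1, 2, 3 and 5).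

**Steps most likely to fail**

1. Step 3 (proposed new method). The enolate could take a proton from the propyl group of 5 or attack C6 instead of the lactone carbonyl. The open-chain anion could also stall before Dieckmann closure, or close in the aldol sense with loss of the aminomethyl branch. The fallback uses known chemistry and sets out from 11. Benzylation of the para and the less hindered ortho hydroxyl (BnBr 2.1 equiv, K2CO3, acetone, reflux) would give 1-[4,6-bis(benzyloxy)-2-hydroxy-3-methylphenyl]butan-1-one F1. Methylation of the remaining chelated hydroxyl between methyl and acyl (MeI, K2CO3, DMF, 60 °C) would give 1-[4,6-bis(benzyloxy)-2-methoxy-3-methylphenyl]butan-1-one F2. Hydrogenolysis (H2, 10% Pd/C, EtOAc) would give 1-(2,4-dihydroxy-6-methoxy-5-methylphenyl)butan-1-one F3. A phenol Mannich reaction at the only free ring carbon of F3 (aq. CH2O, Me2NH, EtOH) would return to the route at 8.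

2. Step 5. Amine elimination could be slow, or the aryl groups could exchange across the new methylene bridge by retro-alkylation, which would lead to symmetrical dimers. The fallback reverses the polarity of the union and sets out from 11. A Mannich reaction with dimethylmethyleneiminium iodide in MeCN would give 1-{3-[(dimethylamino)methyl]-2,4,6-trihydroxy-5-methylphenyl}butan-1-one F4. The quinone methide of F4, formed in warm dioxane, would be captured by the free ring carbon of the ring B phenol 1-(2,4-dihydroxy-6-methoxy-5-methylphenyl)butan-1-one F3, made as described under step 3, and the route is rejoined at 12.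

3. Step 2. Alkylation could occur at the lactone oxygen and give the isomeric 2-methoxy-4-pyranone. The fallback sets the methyl ether before the pyranone ring exists and sets out from 1. Trimethyl orthoformate with catalytic H2SO4, followed by distillation, would give ethyl (2E)-3-methoxy-2-methylbut-2-enoate F5. The lithium dienolate of F5 (LiN(iPr)2, THF, −78 °C) would be acylated at the γ-carbon with butanoyl chloride to ethyl (2E)-3-methoxy-2-methyl-5-oxooct-2-enoate F6. F6 would lactonise on warming with DBU in toluene and return to the route at 5.

**Further compounds**
F1 | step 3 | 1-[4,6-bis(benzyloxy)-2-hydroxy-3-methylphenyl]butan-1-one | CCCC(=O)c1c(O)c(C)c(OCc2ccccc2)cc1OCc1ccccc1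
F2 | step 3 | 1-[4,6-bis(benzyloxy)-2-methoxy-3-methylphenyl]butan-1-one | CCCC(=O)c1c(OC)c(C)c(OCc2ccccc2)cc1OCc1ccccc1
F3 | step 3 | 1-(2,4-dihydroxy-6-methoxy-5-methylphenyl)butan-1-one | CCCC(=O)c1c(OC)c(C)c(O)cc1O
F4 | step 5 | 1-{3-[(dimethylamino)methyl]-2,4,6-trihydroxy-5-methylphenyl}butan-1-one | CCCC(=O)c1c(O)c(C)c(O)c(CN(C)C)c1O
F5 | step 2 | ethyl (2E)-3-methoxy-2-methylbut-2-enoate | CCOC(=O)/C(C)=C(/OC)C
F6 | step 2 | ethyl (2E)-3-methoxy-2-methyl-5-oxooct-2-enoate | CCOC(=O)/C(C)=C(/OC)CC(=O)CCC
A1 | direct plan | 2,6-dihydroxy-4-methoxy-3-methylbenzaldehyde | COc1cc(O)c(C=O)c(O)c1C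
A2 | direct plan | (E)-1-[2,6-bis(benzyloxy)-4-methoxy-3-methylphenyl]pent-1-en-3-one | CCC(=O)/C=C/c1c(OCc2ccccc2)cc(OC)c(C)c1OCc1ccccc1
A3 | direct plan | malonyl dichloride | O=C(Cl)CC(=O)Cl
A4 | direct plan | 2-{[2,6-bis(benzyloxy)-4-methoxy-3-methylphenyl]methyl}-4-methylbenzene-1,3,5-triol | Cc1c(O)cc(O)c(Cc2c(OCc3ccccc3)c(C)c(OC)cc2OCc2ccccc2)c1O
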